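Substrate is what you follow on this board: take one molecule and ask at each fork where its chances lie.

| flask | substrate | catalyst | temperature | remark | time |
|---|---|---|---|---|---|
| theta | 0.80 M | 0.35 mol% | 60 °C | the very flask that is asked about, followed so far |  |
| epsilon | 0.40 M | 0.35 mol% | 60 °C | run made earlier |  |
| flask | 0.80 M | 0.35 mol% | 60 °C |  | 2.0 h |

| run | time / min | target / % | substrate / % |
|---|---|---|---|
| theta | 12.0 | 58.5 | 37.6 |
| theta | 25.0 | 74.7 | 18.2 |
| theta | 40.0 | 77.9 | 9.3 |
| theta | 50.0 | 77.6 | 8.1 |
| theta | 60.0 | 77.5 | 7.3 |
| theta | 80.0 | 73.6 | 6.9 |
| epsilon | 5.00 | 31.9 | 63.1 |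
| epsilon | 8.00 | 45.6 | 50.2 |
| epsilon | 12.0 | 57.8 | 38.6 |
| epsilon | 20.0 | 73.7 | 22.3 |
| epsilon | 40.0 | 81.3 | 9.8 |
| epsilon | 60.0 | 77.4 | 7.2 |

(each reading ± 1 percentage point)

- Monday's: change nothing and wait 1.0 h more
- Sunday's: at 2.0 h raise the temperature by 15 K, then wait 1.0 h
- Friday's: at 2.0 h take out 90% of the target then present, then wait 1.0 h
- Wednesday's: at 2.0 h add catalyst, 100% of the amount charged, then wait 1.0 h

- target taken out counts as made
- the numbers in the tables scatter by 1 percentage point (one standard deviation)
- additions bring no volume worth counting
- the earlier runs do not show what temperature does; that part of a forecast is a guess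

1. target, in percent of the substrate first charged, at 2.0 h
2. what to do for the largest gain in target; "none" if nothing gains more than 2 percentage points (Monday's / Sunday's / Friday's / Wednesday's / none)
3. target present, with what was taken out counted in, in percent of the substrate first charged, after Friday's
4. target present, with what was taken out counted in, in percent of the substrate first charged, after Wednesday's

Draw the curve first. The epsilon run has 63.1% of its substrate left at 5.00 min, so the start runs at about 0.0921 min⁻¹. The theta run, at twice the concentration, reads 37.6% of substrate at 12.0 min against 38.6% in epsilon, so at that time the two readings differ by no more than their scatter. That constant halves substrate by 7.53 min, and in the epsilon run target crosses substrate between two readings: at 8.00 min target is still lower, and at 12.0 min it is higher. The knee comes near 40.0 min, where theta's target has its highest reading, 77.9%.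

In the theta run substrate then flattens out, with 6.9% still read at 80.0 min. At 60.0 min the theta run gives a ratio of 10.6; call this the resting ratio, [target]/[substrate] once their exchange has gone quiet, an apparent equilibrium constant. It is a reading, and a small substrate value carries the scatter. A molecule in this pool of two is target with a chance of 91.4%. The pool itself leaks, at 0.00260 min⁻¹ between 25.0 min and 80.0 min. Carried to 2.0 h, that leaves a pool of 72.5%, so my own target is 66.3%. Taking out 90% of it and letting the remainder return to the ratio gives me 71.4% before any further leak.

The forecast says 66%, Friday's, 69.5% and 56%, holding that “the target is lost slowly, first order”.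

The flask gives 67.2%; Friday's gains 9.4 percentage points, with 76.7% after it and 62.4% after Wednesday's.

    substrate ⇌ target (K = 10.6, k = 0.0840 min⁻¹, Ea = 107 kJ mol⁻¹, ΔH = −11.0 kJ mol⁻¹)
    2 substrate → homo dimer (k = 0.00377 M⁻¹ min⁻¹, Ea = 88.0 kJ mol⁻¹)
    target ⇌ isomer of the product A (K = 0.560, k = 0.00384 min⁻¹, Ea = 101 kJ mol⁻¹, ΔH = −46.0 kJ mol⁻¹)
    isomer of the product A + catalyst ⇌ isomer of the product B + catalyst, rate k4*[catalyst]*[isomer of the product A] forward; the back reaction follows from the equilibrium constant (K = 0.0700, k = 1.73 M⁻¹ min⁻¹, Ea = 80.0 kJ mol⁻¹, ΔH = −27.0 kJ mol⁻¹)
    (constants at 60 °C)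

At 2.00 h the flask holds 21.0% of isomer of the product A, and its [target]/[substrate] is 10.4, close to the resting ratio. Friday's leaves substrate and target together at 13.2%, of which the resting ratio makes 12.1% target, yet after the wait the flask holds 16.2% of target besides what was taken out. The neighbour flask, the same charge read at 50 min, stands at a ratio of 9.19, below the resting ratio of 10.6.

The runs stem from a simulated flask for substances that don't exist, noise included.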